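**Retrosynthetic overview**
1. Target ⇒ the 6-(1-bromopropyl)tribromopyranone, with the second C1′–Br set by radical (Wohl–Ziegler) bromination. That bromide ⇒ the C1′ carbinol (OH → Br).
2. Carbinol ⇒ 3,5-dibromo-4H-pyran-4-one + propanal + a "Br+" source. The ring–C1′ bond and the C2–Br bond both come from magnesiation of the two equivalent ring C–H bonds. The C–C bond is made first, so that the alkoxide masks the lateral (vinylogous) acidity during the second metalation.
3. 3,5-Dibromo-4H-pyran-4-one ⇒ 4H-pyran-4-one by electrophilic bromination.
4. Rings: the only ring (the 4-pyranone) is bought intact, so there is no ring-forming step.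

Assumption: the target SMILES has no stereocentre (C1′ carries two identical Br) and no stereogenic double bond. The target is therefore achiral and the "single enantiomer" demand is void. The one stereocentre of intermediates 5–9 is carried as a racemate and is erased in step 4.

**Step 1**
Reactants: 1 4H-pyran-4-one
Product: 2 3,5-dibromo-4H-pyran-4-one
Conditions: Br2 (2.3 equiv), NaOAc (2.5 equiv), AcOH, 60 °C
Reagents that add atoms: bromine, BrBr
Why: Electrophilic bromination (addition–elimination, SEAr type) hits only C3 and C5, the nucleophilic β-carbons of the two enol-ether units, while acetate takes up HBr so the pyranone is not tied up as an unreactive hydroxypyrylium salt, and no stereocentre is formed.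

**Step 2**
Reactants: 2 3,5-dibromo-4H-pyran-4-one; 3 propanal
Product: 8 (±)-2,3,5-tribromo-6-(1-hydroxypropyl)-4H-pyran-4-one, via pyranon-2-ylmagnesium chloride 4 (not isolated), via dibromo magnesium alkoxide 5 (not isolated), via C6-magnesiated alkoxide 6 (not isolated), via tribromo magnesium alkoxide 7 (not isolated)
Conditions: TMPMgCl·LiCl (1.1 equiv), THF, −40 °C, 30 min; 3 (1.05 equiv), −40 °C, 30 min; TMPMgCl·LiCl (1.3 equiv), −40 °C, 1 h; (BrCl2C)2 (1.6 equiv), −40 → 0 °C; sat. aq NH4Cl
Reagents that add atoms: 1,2-dibromo-1,1,2,2-tetrachloroethane, ClC(Cl)(Br)C(Cl)(Cl)Br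
Why: Deprotonative magnesiation with the hindered, non-nucleophilic Knochel–Hauser base removes the acidic ring C–H (alpha to the ring O, ortho to Br), the Grignard adds 1,2 to propanal (C1′ is formed racemic and is erased in step 4), the alkoxide so formed shuts down lateral deprotonation so the second magnesiation takes the only remaining ring C–H, and bromine transfer from (BrCl2C)2 then sets the C–Br bond.

**Step 3**
Reactants: 8 (±)-2,3,5-tribromo-6-(1-hydroxypropyl)-4H-pyran-4-one
Product: 9 (±)-2,3,5-tribromo-6-(1-bromopropyl)-4H-pyran-4-one
Conditions: PBr3 (0.4 equiv), CH2Cl2, 0 °C → rt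
Reagents that add atoms: phosphorus tribromide, BrP(Br)Br
Why: Alcohol-to-bromide substitution with PBr3 (SN2 on the bromophosphite ester) is favoured at this benzylic-like carbon vinylogously alpha to the carbonyl, any bromide attack at the electrophilic C2–Br is degenerate because no other halide is present, and the stereocentre stays racemic.

**Step 4**
Reactants: 9 (±)-2,3,5-tribromo-6-(1-bromopropyl)-4H-pyran-4-one
Product: 10 2,3,5-tribromo-6-(1,1-dibromopropyl)-4H-pyran-4-one (target)
Conditions: NBS (1.3 equiv), AIBN (10 mol %), PhCF3, reflux, visible light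
Reagents that add atoms: N-bromosuccinimide, O=C1CCC(=O)N1Br
Why: In this Wohl–Ziegler radical bromination the bromine atom abstracts the weakest C–H, the one at C1′ whose radical is stabilised by the alpha bromine and by conjugation with the pyranone, every ring position is already blocked, and the only stereocentre is destroyed to give the achiral target.

**Compound list**
1 | 4H-pyran-4-one | O=c1ccocc1 | starting material
2 | 3,5-dibromo-4H-pyran-4-one | O=c1c(Br)cocc1Br | intermediate
3 | propanal | CCC=O | starting material
4 | (3,5-dibromo-4-oxo-4H-pyran-2-yl)magnesium chloride (LiCl complex, drawn without LiCl) | O=c1c(Br)coc([Mg]Cl)c1Br | intermediate (not isolated)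
5 | (±)-chloromagnesium 1-(3,5-dibromo-4-oxo-4H-pyran-2-yl)propan-1-olate | CCC(O[Mg]Cl)c1occ(Br)c(=O)c1Br | intermediate (not isolated)
6 | (±)-chloromagnesium 1-[3,5-dibromo-6-(chloromagnesio)-4-oxo-4H-pyran-2-yl]propan-1-olate | CCC(O[Mg]Cl)c1oc([Mg]Cl)c(Br)c(=O)c1Br | intermediate (not isolated)
7 | (±)-chloromagnesium 1-(3,5,6-tribromo-4-oxo-4H-pyran-2-yl)propan-1-olate | CCC(O[Mg]Cl)c1oc(Br)c(Br)c(=O)c1Br | intermediate (not isolated)
8 | (±)-2,3,5-tribromo-6-(1-hydroxypropyl)-4H-pyran-4-one | CCC(O)c1oc(Br)c(Br)c(=O)c1Br | intermediate
9 | (±)-2,3,5-tribromo-6-(1-bromopropyl)-4H-pyran-4-one | CCC(Br)c1oc(Br)c(Br)c(=O)c1Br | intermediate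
10 | 2,3,5-tribromo-6-(1,1-dibromopropyl)-4H-pyran-4-one (achiral) | CCC(Br)(Br)c1oc(Br)c(Br)c(=O)c1Br | target

Total step count: 4. Longest linear sequence: 4 (1 → 2 → 8 → 9 → 10).

**Steps most likely to fail**

Step 4 is most at risk. The C1′–H is electron-poor, and its radical is twisted out of conjugation by the neighbouring ring bromine. Abstraction may therefore be slow, and bromination at C2′ or loss of HBr followed by Br2 addition may compete. The fallback sets out from 9 and comes back at 10. It replaces radical H-abstraction by polar, vinylogous-enolate chemistry. Compound 9 is deprotonated at its now very acidic C1′–H with LiHMDS (1.05 equiv, THF, −78 °C). This gives lithium 3,5,6-tribromo-2-(1-bromopropylidene)-2H-pyran-4-olate F1 (E/Z irrelevant). F1 is brominated at the exocyclic carbon with 1,2-dibromotetrachloroethane, which restores the pyranone and gives 10.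

Step 2 is second. Three failures are possible:
- The 2-magnesiated pyranone may attack a second pyranone molecule.
- The second metalation of the anionic alkoxide 5 may stall.
- The fresh C2–Br may be attacked by alkoxide or chloride before the quench.

The fallback sets out from 2 and comes back at 8. It inverts the order of bond formation and isolates in between, so the bromination is done on a substrate with no side chain at all. Grignard 4, made as before, is quenched with 1,2-dibromotetrachloroethane instead of propanal, and 2,3,5-tribromo-4H-pyran-4-one F2 is isolated. Its single remaining C–H is magnesiated (TMPMgCl·LiCl, THF, −78 °C) to (3,5,6-tribromo-4-oxo-4H-pyran-2-yl)magnesium chloride F3. F3 adds to propanal 3 to give alkoxide 7 and, after the quench, 8.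

Step 3 is third. The hindered, electron-poor carbinol may stop at the phosphite ester or eliminate to the propenyl compound. The fallback sets out from 8 and comes back at 9. It exchanges in-situ P(III) activation for a discrete sulfonate followed by an external-bromide SN2. Compound 8 is treated with Ms2O and 2,6-lutidine (CH2Cl2, −20 °C). MsCl is avoided, so no chloride can exchange with C2–Br. This gives (±)-1-(3,5,6-tribromo-4-oxo-4H-pyran-2-yl)propyl methanesulfonate F4. F4 is displaced with LiBr in acetone at room temperature to give 9.

**Further compounds**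
F1 | step 4 | lithium 3,5,6-tribromo-2-(1-bromopropylidene)-2H-pyran-4-olate | CCC(Br)=C1OC(Br)=C(Br)C([O-])=C1Br.[Li+]
F2 | step 2 | 2,3,5-tribromo-4H-pyran-4-one | O=c1c(Br)coc(Br)c1Br
F3 | step 2 | (3,5,6-tribromo-4-oxo-4H-pyran-2-yl)magnesium chloride | O=c1c(Br)c([Mg]Cl)oc(Br)c1Br
F4 | step 3 | (±)-1-(3,5,6-tribromo-4-oxo-4H-pyran-2-yl)propyl methanesulfonate | CCC(OS(C)(=O)=O)c1oc(Br)c(Br)c(=O)c1Br
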